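**Retrosynthetic overview**
1. The target is eight benzene rings (A to H) joined by seven diaryl ether bonds; no ring is built, the rings are bought and joined in the order A, B, C, D, E, F, G, H.
2. Each ether bond is cut to a phenoxide plus a fluorobenzaldehyde (metal-free SNAr), not to the usual copper-mediated coupling of protected halophenols.
3. The formyl group that activates the fluoride is then converted by Baeyer–Villiger (Dakin) oxidation into the next phenol oxygen ("formyl relay"), one pot per ring, with no protecting-group changes.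
4. Only two monomers are needed: 2-fluoro-3,4,5-trimethoxybenzaldehyde (rings B, D, F) and 4-fluoro-3,5-dimethoxybenzaldehyde (rings C, E, G, H); ring A is 3,5-dimethoxyphenol.
5. The end game is a Dakin oxidation on ring H and cleavage of all 19 methyl ethers.

Assumption: the target SMILES has no stereocentre and no stable stereo-axis, so the compound is achiral and no stereocontrol is needed; no step creates a stereocentre.

Naming: ring letters follow the target SMILES from left to right (ring A is the 3,5-dihydroxyphenyl end, ring H the 2,4,6-trihydroxyphenyl end). In every chain intermediate each target hydroxyl is a methyl ether unless stated. "AB aldehyde", "ABC phenol" and so on are drawn in the compound list.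

**Step 1**
Reactants: 1 3,4,5-trimethoxybenzaldehyde
Product: 2 3,4,5-trimethoxy-2-nitrobenzaldehyde
Conditions: HNO3 (65%), AcOH, 0 °C → rt
Reagents that add atoms: nitric acid, O[N+](=O)[O-]
Why: Electrophilic aromatic nitration; the two free ring positions are equivalent, so a single mononitro product forms.

**Step 2**
Reactants: 2 3,4,5-trimethoxy-2-nitrobenzaldehyde
Product: 3 2-fluoro-3,4,5-trimethoxybenzaldehyde
Conditions: anhydrous NMe4F, DMF, 80 °C
Reagents that add atoms: tetramethylammonium fluoride, C[N+](C)(C)C.[F-]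
Why: SNAr fluorodenitration; the nitro group is twisted out of conjugation by the flanking CHO and OMe groups and leaves from a Meisenheimer complex stabilised by the ortho-formyl group.

**Step 3**
Reactants: 4 3,5-dimethoxybenzaldehyde
Product: 5 2-(3,5-dimethoxyphenyl)-1,3-dioxolane
Conditions: HOCH2CH2OH, p-toluenesulfonic acid monohydrate (cat.), toluene, reflux, Dean–Stark
Reagents that add atoms: ethylene glycol, OCCO
Why: Acid-catalysed acetalisation masks the aldehyde against n-BuLi.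

**Step 4**
Reactants: 5 2-(3,5-dimethoxyphenyl)-1,3-dioxolane
Product: 8 4-fluoro-3,5-dimethoxybenzaldehyde, via aryllithium 6 (not isolated), via fluoro dioxolane 7 (not isolated)
Conditions: n-BuLi, THF, 0 °C; NFSI, −78 °C → rt; then 2 M HCl, rt
Reagents that add atoms: N-fluorobenzenesulfonimide, O=S(=O)(c1ccccc1)N(F)S(=O)(=O)c1ccccc1; water, O
Why: Directed ortho-metalation removes the proton between the two methoxy groups, the aryllithium undergoes electrophilic fluorination by the N–F reagent, and aqueous acid hydrolyses the acetal.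

**Step 5**
Reactants: 9 3,5-dimethoxyphenol; 3 2-fluoro-3,4,5-trimethoxybenzaldehyde
Product: 10 AB aldehyde
Conditions: Cs2CO3, DMSO, 120 °C, argon
Reagents that add atoms: none
Why: SNAr; the cesium phenoxide displaces the fluoride ortho to the formyl group, which stabilises the Meisenheimer intermediate.

**Step 6**
Reactants: 10 AB aldehyde; 8 4-fluoro-3,5-dimethoxybenzaldehyde
Product: 13 ABC aldehyde, via AB formate 11 (not isolated), via AB phenol 12 (not isolated)
Conditions: mCPBA (1.1 equiv), CH2Cl2, 0 °C → rt; then Cs2CO3, MeOH, rt; evaporate; then 8, DMSO, 130 °C, argon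
Reagents that add atoms: mCPBA, O=C(OO)c1cccc(Cl)c1
Why: Baeyer–Villiger (Dakin) oxidation of the electron-rich aldehyde gives the aryl formate by aryl migration, methanolysis frees the phenoxide, and this displaces the fluoride para to the formyl group of 8 by SNAr.

**Step 7**
Reactants: 13 ABC aldehyde; 3 2-fluoro-3,4,5-trimethoxybenzaldehyde
Product: 16 ABCD aldehyde, via ABC formate 14 (not isolated), via ABC phenol 15 (not isolated)
Conditions: mCPBA (1.1 equiv), CH2Cl2, 0 °C → rt; then Cs2CO3, MeOH, rt; evaporate; then 3, DMSO, 130 °C, argon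
Reagents that add atoms: mCPBA, O=C(OO)c1cccc(Cl)c1
Why: Dakin oxidation of the 4-aryloxy-3,5-dimethoxybenzaldehyde (the same type as 3,4,5-trimethoxybenzaldehyde to its phenol) gives an unhindered phenoxide, which attacks the ortho-formyl-activated fluoride of 3 by SNAr.

**Step 8**
Reactants: 16 ABCD aldehyde; 8 4-fluoro-3,5-dimethoxybenzaldehyde
Product: 19 ABCDE aldehyde, via ABCD formate 17 (not isolated), via ABCD phenol 18 (not isolated)
Conditions: mCPBA (1.1 equiv), CH2Cl2, 0 °C → rt; then Cs2CO3, MeOH, rt; evaporate; then 8, DMSO, 130 °C, argon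
Reagents that add atoms: mCPBA, O=C(OO)c1cccc(Cl)c1
Why: Same Dakin oxidation, formate methanolysis and SNAr sequence as step 6, with the ring D phenoxide attacking 8.

**Step 9**
Reactants: 19 ABCDE aldehyde; 3 2-fluoro-3,4,5-trimethoxybenzaldehyde
Product: 22 ABCDEF aldehyde, via ABCDE formate 20 (not isolated), via ABCDE phenol 21 (not isolated)
Conditions: mCPBA (1.1 equiv), CH2Cl2, 0 °C → rt; then Cs2CO3, MeOH, rt; evaporate; then 3, DMSO, 130 °C, argon
Reagents that add atoms: mCPBA, O=C(OO)c1cccc(Cl)c1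
Why: Same Dakin oxidation, formate methanolysis and SNAr sequence as step 7, with the ring E phenoxide attacking 3.

**Step 10**
Reactants: 22 ABCDEF aldehyde; 8 4-fluoro-3,5-dimethoxybenzaldehyde
Product: 25 ABCDEFG aldehyde, via ABCDEF formate 23 (not isolated), via ABCDEF phenol 24 (not isolated)
Conditions: mCPBA (1.1 equiv), CH2Cl2, 0 °C → rt; then Cs2CO3, MeOH, rt; evaporate; then 8, DMSO, 130 °C, argon
Reagents that add atoms: mCPBA, O=C(OO)c1cccc(Cl)c1
Why: Same Dakin oxidation, formate methanolysis and SNAr sequence as step 6, with the ring F phenoxide attacking 8.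

**Step 11**
Reactants: 25 ABCDEFG aldehyde; 8 4-fluoro-3,5-dimethoxybenzaldehyde
Product: 28 ABCDEFGH aldehyde, via ABCDEFG formate 26 (not isolated), via ABCDEFG phenol 27 (not isolated)
Conditions: mCPBA (1.1 equiv), CH2Cl2, 0 °C → rt; then Cs2CO3, MeOH, rt; evaporate; then 8, DMSO, 130 °C, argon
Reagents that add atoms: mCPBA, O=C(OO)c1cccc(Cl)c1
Why: Dakin oxidation then SNAr; the ring G phenoxide (flanked only by hydrogens) displaces the fluoride para to the formyl group of 8 to add the last ring.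

**Step 12**
Reactants: 28 ABCDEFGH aldehyde
Product: 30 ABCDEFGH phenol, via ABCDEFGH formate 29 (not isolated)
Conditions: mCPBA, CH2Cl2, 0 °C → rt; then Et3N, MeOH, rt
Reagents that add atoms: mCPBA, O=C(OO)c1cccc(Cl)c1
Why: Baeyer–Villiger (Dakin) oxidation turns the last formyl group into the 4-hydroxyl of ring H after amine-catalysed methanolysis of the formate.

**Step 13**
Reactants: 30 ABCDEFGH phenol
Product: 31 target icosaphenol CNP0319661.0
Conditions: BBr3 (excess), CH2Cl2, −78 °C → rt; then degassed H2O; reversed-phase chromatography under argon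
Reagents that add atoms: none
Why: Lewis-acid ether cleavage (BBr3 demethylation) removes all 19 methyl groups as bromomethane while the diaryl ether bonds, which cannot undergo SN2 at an aryl carbon, stay intact.

**Compound list**
1 | 3,4,5-trimethoxybenzaldehyde | COc1cc(C=O)cc(OC)c1OC | starting material
2 | 3,4,5-trimethoxy-2-nitrobenzaldehyde | COc1cc(C=O)c([N+](=O)[O-])c(OC)c1OC | intermediate
3 | 2-fluoro-3,4,5-trimethoxybenzaldehyde | COc1cc(C=O)c(F)c(OC)c1OC | intermediate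
4 | 3,5-dimethoxybenzaldehyde | COc1cc(C=O)cc(OC)c1 | starting material
5 | 2-(3,5-dimethoxyphenyl)-1,3-dioxolane | COc1cc(OC)cc(C2OCCO2)c1 | intermediate
6 | aryllithium: [4-(1,3-dioxolan-2-yl)-2,6-dimethoxyphenyl]lithium | [Li]c1c(OC)cc(C2OCCO2)cc1OC | intermediate
7 | fluoro dioxolane: 2-(4-fluoro-3,5-dimethoxyphenyl)-1,3-dioxolane | COc1cc(C2OCCO2)cc(OC)c1F | intermediate
8 | 4-fluoro-3,5-dimethoxybenzaldehyde | COc1cc(C=O)cc(OC)c1F | intermediate
9 | 3,5-dimethoxyphenol | COc1cc(O)cc(OC)c1 | starting material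
10 | AB aldehyde: 2-(3,5-dimethoxyphenoxy)-3,4,5-trimethoxybenzaldehyde | COc1cc(OC)cc(Oc2c(C=O)cc(OC)c(OC)c2OC)c1 | intermediate
11 | AB formate: 2-(3,5-dimethoxyphenoxy)-3,4,5-trimethoxyphenyl formate | COc1cc(OC)cc(Oc2c(OC=O)cc(OC)c(OC)c2OC)c1 | intermediate
12 | AB phenol: 2-(3,5-dimethoxyphenoxy)-3,4,5-trimethoxyphenol | COc1cc(OC)cc(Oc2c(O)cc(OC)c(OC)c2OC)c1 | intermediate
13 | ABC aldehyde: 4-[2-(3,5-dimethoxyphenoxy)-3,4,5-trimethoxyphenoxy]-3,5-dimethoxybenzaldehyde | COc1cc(OC)cc(Oc2c(Oc3c(OC)cc(C=O)cc3OC)cc(OC)c(OC)c2OC)c1 | intermediate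
14 | ABC formate: formate ester of 15 | COc1cc(OC)cc(Oc2c(Oc3c(OC)cc(OC=O)cc3OC)cc(OC)c(OC)c2OC)c1 | intermediate
15 | ABC phenol: 4-[2-(3,5-dimethoxyphenoxy)-3,4,5-trimethoxyphenoxy]-3,5-dimethoxyphenol | COc1cc(OC)cc(Oc2c(Oc3c(OC)cc(O)cc3OC)cc(OC)c(OC)c2OC)c1 | intermediate
16 | ABCD aldehyde: 15 O-arylated by a 6-formyl-2,3,4-trimethoxyphenyl group (ring D) | COc1cc(OC)cc(Oc2c(Oc3c(OC)cc(Oc4c(C=O)cc(OC)c(OC)c4OC)cc3OC)cc(OC)c(OC)c2OC)c1 | intermediate
17 | ABCD formate: formate ester of 18 | COc1cc(OC)cc(Oc2c(Oc3c(OC)cc(Oc4c(OC=O)cc(OC)c(OC)c4OC)cc3OC)cc(OC)c(OC)c2OC)c1 | intermediate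
18 | ABCD phenol: 16 with OH in place of CHO on ring D | COc1cc(OC)cc(Oc2c(Oc3c(OC)cc(Oc4c(O)cc(OC)c(OC)c4OC)cc3OC)cc(OC)c(OC)c2OC)c1 | intermediate
19 | ABCDE aldehyde: 18 O-arylated by a 4-formyl-2,6-dimethoxyphenyl group (ring E) | COc1cc(OC)cc(Oc2c(Oc3c(OC)cc(Oc4c(Oc5c(OC)cc(C=O)cc5OC)cc(OC)c(OC)c4OC)cc3OC)cc(OC)c(OC)c2OC)c1 | intermediate
20 | ABCDE formate: formate ester of 21 | COc1cc(OC)cc(Oc2c(Oc3c(OC)cc(Oc4c(Oc5c(OC)cc(OC=O)cc5OC)cc(OC)c(OC)c4OC)cc3OC)cc(OC)c(OC)c2OC)c1 | intermediate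
21 | ABCDE phenol: 19 with OH in place of CHO on ring E | COc1cc(OC)cc(Oc2c(Oc3c(OC)cc(Oc4c(Oc5c(OC)cc(O)cc5OC)cc(OC)c(OC)c4OC)cc3OC)cc(OC)c(OC)c2OC)c1 | intermediate
22 | ABCDEF aldehyde: 21 O-arylated by a 6-formyl-2,3,4-trimethoxyphenyl group (ring F) | COc1cc(OC)cc(Oc2c(Oc3c(OC)cc(Oc4c(Oc5c(OC)cc(Oc6c(C=O)cc(OC)c(OC)c6OC)cc5OC)cc(OC)c(OC)c4OC)cc3OC)cc(OC)c(OC)c2OC)c1 | intermediate
23 | ABCDEF formate: formate ester of 24 | COc1cc(OC)cc(Oc2c(Oc3c(OC)cc(Oc4c(Oc5c(OC)cc(Oc6c(OC=O)cc(OC)c(OC)c6OC)cc5OC)cc(OC)c(OC)c4OC)cc3OC)cc(OC)c(OC)c2OC)c1 | intermediate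
24 | ABCDEF phenol: 22 with OH in place of CHO on ring F | COc1cc(OC)cc(Oc2c(Oc3c(OC)cc(Oc4c(Oc5c(OC)cc(Oc6c(O)cc(OC)c(OC)c6OC)cc5OC)cc(OC)c(OC)c4OC)cc3OC)cc(OC)c(OC)c2OC)c1 | intermediate
25 | ABCDEFG aldehyde: 24 O-arylated by a 4-formyl-2,6-dimethoxyphenyl group (ring G) | COc1cc(OC)cc(Oc2c(Oc3c(OC)cc(Oc4c(Oc5c(OC)cc(Oc6c(Oc7c(OC)cc(C=O)cc7OC)cc(OC)c(OC)c6OC)cc5OC)cc(OC)c(OC)c4OC)cc3OC)cc(OC)c(OC)c2OC)c1 | intermediate
26 | ABCDEFG formate: formate ester of 27 | COc1cc(OC)cc(Oc2c(Oc3c(OC)cc(Oc4c(Oc5c(OC)cc(Oc6c(Oc7c(OC)cc(OC=O)cc7OC)cc(OC)c(OC)c6OC)cc5OC)cc(OC)c(OC)c4OC)cc3OC)cc(OC)c(OC)c2OC)c1 | intermediate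
27 | ABCDEFG phenol: 25 with OH in place of CHO on ring G | COc1cc(OC)cc(Oc2c(Oc3c(OC)cc(Oc4c(Oc5c(OC)cc(Oc6c(Oc7c(OC)cc(O)cc7OC)cc(OC)c(OC)c6OC)cc5OC)cc(OC)c(OC)c4OC)cc3OC)cc(OC)c(OC)c2OC)c1 | intermediate
28 | ABCDEFGH aldehyde: 27 O-arylated by a 4-formyl-2,6-dimethoxyphenyl group (ring H) | COc1cc(OC)cc(Oc2c(Oc3c(OC)cc(Oc4c(Oc5c(OC)cc(Oc6c(Oc7c(OC)cc(Oc8c(OC)cc(C=O)cc8OC)cc7OC)cc(OC)c(OC)c6OC)cc5OC)cc(OC)c(OC)c4OC)cc3OC)cc(OC)c(OC)c2OC)c1 | intermediate
29 | ABCDEFGH formate: formate ester of 30 | COc1cc(OC)cc(Oc2c(Oc3c(OC)cc(Oc4c(Oc5c(OC)cc(Oc6c(Oc7c(OC)cc(Oc8c(OC)cc(OC=O)cc8OC)cc7OC)cc(OC)c(OC)c6OC)cc5OC)cc(OC)c(OC)c4OC)cc3OC)cc(OC)c(OC)c2OC)c1 | intermediate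
30 | ABCDEFGH phenol: nonadeca-O-methyl ether of the target with a free 4-OH on ring H | COc1cc(OC)cc(Oc2c(Oc3c(OC)cc(Oc4c(Oc5c(OC)cc(Oc6c(Oc7c(OC)cc(Oc8c(OC)cc(O)cc8OC)cc7OC)cc(OC)c(OC)c6OC)cc5OC)cc(OC)c(OC)c4OC)cc3OC)cc(OC)c(OC)c2OC)c1 | intermediate
31 | CNP0319661.0, octameric icosaphenol (achiral) | Oc1cc(O)cc(Oc2c(Oc3c(O)cc(Oc4c(Oc5c(O)cc(Oc6c(Oc7c(O)cc(Oc8c(O)cc(O)cc8O)cc7O)cc(O)c(O)c6O)cc5O)cc(O)c(O)c4O)cc3O)cc(O)c(O)c2O)c1 | target

**Totals**
Total step count: 13.
Longest linear sequence: 11 steps (1 → 2 → 3 → 10 → 13 → 16 → 19 → 22 → 25 → 28 → 30 → 31, that is steps 1, 2 and 5 to 13). Steps 3 and 4 form a two-step side branch to monomer 8.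

**Three steps most likely to fail, with fallbacks**

Step 2 (fluorodenitration) is at risk because the ring carries three donor methoxy groups and the liberated nitrite or basic fluoride can attack the aldehyde or the product. The fallback sets out from 2 and comes back at 3, replacing SNAr by a Balz–Schiemann sequence. Reduce the nitro group with Fe powder in AcOH/EtOH at 70 °C to 2-amino-3,4,5-trimethoxybenzaldehyde F1. Diazotise with NaNO2 and aqueous HBF4 at 0 °C to 6-formyl-2,3,4-trimethoxybenzenediazonium tetrafluoroborate F2. Heat the dry salt in 1,2-dichlorobenzene at 120 °C to give 3.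

Step 6 is the first test of the relay on monomer 8, whose fluoride is flanked by two methoxy groups; the same concern applies to steps 8, 10 and 11. Either slow SNAr or over-oxidation of the electron-rich rings by mCPBA could stop it. The fallback sets out from 5 (for the electrophile) and from 10 (for the nucleophile) and comes back at 13, replacing SNAr by a copper-catalysed Ullmann-type coupling. Lithiate 5 with n-BuLi as in step 4 (giving 6) and quench with I2 to obtain 2-(4-iodo-3,5-dimethoxyphenyl)-1,3-dioxolane F3. Hydrolyse with 2 M HCl to 4-iodo-3,5-dimethoxybenzaldehyde F4. Separately oxidise 10 with mCPBA and cleave the formate 11 with Et3N/MeOH, this time isolating phenol 12. Couple 12 with F4 using CuI, picolinic acid and K3PO4 in DMSO at 90 °C to give 13; the para-formyl group speeds the coupling and the Dakin relay continues unchanged.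

Step 13 must cleave 19 methyl ethers and deliver an icosaphenol with three pyrogallol-type rings that oxidises readily in air; incomplete cleavage or loss on isolation is likely. The fallback sets out from 30 and comes back at 31, using trap and release instead of direct isolation. Run the BBr3 cleavage as before, then add Ac2O and pyridine to the crude, unisolated polyphenol to give the icosa-O-acetyl derivative of 31 F5. This is stable, can be purified on silica, and can be separated from partly methylated material. Remove the acetyl groups with HCl in degassed MeOH (from AcCl) at rt under argon and evaporate to obtain 31.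

**Further compounds**
F1 | step 2 | 2-amino-3,4,5-trimethoxybenzaldehyde | COc1cc(C=O)c(N)c(OC)c1OC
F2 | step 2 | 6-formyl-2,3,4-trimethoxybenzenediazonium tetrafluoroborate | COc1cc(C=O)c([N+]#N)c(OC)c1OC.F[B-](F)(F)F
F3 | step 6 | 2-(4-iodo-3,5-dimethoxyphenyl)-1,3-dioxolane | COc1cc(C2OCCO2)cc(OC)c1I
F4 | step 6 | 4-iodo-3,5-dimethoxybenzaldehyde | COc1cc(C=O)cc(OC)c1I
F5 | step 13 | icosa-O-acetyl derivative of 31 | CC(=O)Oc1cc(OC(C)=O)cc(Oc2c(Oc3c(OC(C)=O)cc(Oc4c(Oc5c(OC(C)=O)cc(Oc6c(Oc7c(OC(C)=O)cc(Oc8c(OC(C)=O)cc(OC(C)=O)cc8OC(C)=O)cc7OC(C)=O)cc(OC(C)=O)c(OC(C)=O)c6OC(C)=O)cc5OC(C)=O)cc(OC(C)=O)c(OC(C)=O)c4OC(C)=O)cc3OC(C)=O)cc(OC(C)=O)c(OC(C)=O)c2OC(C)=O)c1
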